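**Retrosynthetic overview**

- Numbering follows 3,7-dioxabicyclo[3.3.0]octane: C1 (OAc), C2 (guaiacyl), O3, C4, C5 (H), C6 (veratryl), O7, C8. Ring A is C1–C2–O3–C4–C5 and ring B is C5–C6–O7–C8–C1. The target is (1S,2R,5R,6S), with both aryl groups exo (cis to OAc and to H5).
- The plan rests on the four-carbon run C8–C1–C5–C4 shared by rings A and B and oxygenated at the quaternary C1. It maps onto HO2C–CH(OH)–CH2–CO2H of L-malic acid, whose carbinol carbon must take a fourth substituent while keeping its sense of chirality.
- Endgame: the phenol comes from its benzyl ether and the acetate from the C1 alcohol. The CH2 groups C4 and C8 come from lactone carbonyls by a reduction that never breaks the benzylic C2–O3 and C6–O7 bonds.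
- Ring B (formed second): C5–C6 and O7–C8 arise from an aldol of the ring A lactone enolate with veratraldehyde, whose alkoxide takes over the dioxolanone acyl carbon C8.
- Ring A (formed first): C1–C2 and O3–C4 arise from the aldol of the dianion of the malic acid pivaldehyde acetal with O-benzylvanillin, followed by lactonisation. The acetal carbon stores the chirality while C1 is planar.

Key step: step 2

Remark: 5 and 8 are drawn in their neutral forms although 8 exists in the flask as its potassium alkoxide, and the lactol carbons C4 and C8 of 10 are left undefined because step 5 turns both into CH2.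

**Step 1**
Reactants: 1 L-malic acid; 2 pivaldehyde
Product: 3 2-[(2S,4S)-2-tert-butyl-5-oxo-1,3-dioxolan-4-yl]acetic acid (cis)
Conditions: cat. TsOH·H2O, cat. H2SO4, pentane, reflux, Dean–Stark trap; recrystallisation
Reagents that add atoms: none
Why: Acid-catalysed acetalisation with azeotropic removal of water ties up the α-hydroxy acid unit as the five-membered dioxolanone (favoured over the six-membered dioxanone through the β-carboxyl), and because the acetal carbon equilibrates under these conditions it settles as the cis (2S) isomer, which is purified by crystallisation.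

**Step 2**
Reactants: 3 2-[(2S,4S)-2-tert-butyl-5-oxo-1,3-dioxolan-4-yl]acetic acid; 4 4-(benzyloxy)-3-methoxybenzaldehyde
Product: 6 (2S,5R,6R)-6-[4-(benzyloxy)-3-methoxyphenyl]-2-tert-butyl-1,3,7-trioxaspiro[4.4]nonane-4,8-dione, via aldol hydroxy acid 5 (not isolated)
Conditions: LiN(SiMe3)2 (2.2 equiv), THF, −78 °C; 4, −78 °C; 1 M HCl to pH 2; then cat. PPTS, 4 Å MS, CH2Cl2, rt
Reagents that add atoms: none
Why: LiN(SiMe3)2 first makes the lithium carboxylate and then removes the C1 proton next to the dioxolanone carbonyl, the negative charge on the side chain keeping its CH2 group (C5) from being deprotonated and so closing the path to β-elimination of the ring oxygen, and the resulting enolate adds to aldehyde 4 to form C1–C2. The closest known reaction type is the alkylation and aldol addition of lithium enolates of 2-tert-butyl-1,3-dioxolan-4-ones made from α-hydroxy acids (self-regeneration of a stereocentre). C1 is flat in the enolate, yet the acetal carbon installed in step 1 still holds the malic acid chirality and its tert-butyl group screens one face, so 4 bonds where the proton sat and C1 is substituted with net retention. C2 is set in a Zimmerman–Traxler chair in which the five-membered ring locks OLi cis to the CH2CO2Li branch, so that an equatorial aryl group gives the C5/O3-syn adduct 5, the one whose aryl group ends up cis to the C1 oxygen on ring A; this simple diastereoselection is the selectivity the step needs most and is the least certain, and a C2 epimer would be removed by chromatography or crystallisation of 6. Ring A closes after acidification by 5-exo-trig addition–elimination of the C2 hydroxyl on the side-chain carboxyl C4 (O3–C4), helped by the quaternary C1, while the alternative attack on the dioxolanone carbonyl would need a four-membered ring, so the acetal stays in place for step 3. The weak acid PPTS keeps the closure at the acyl carbon and avoids ionisation of the electron-rich benzylic alcohol, so C2 is not scrambled.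

**Step 3**
Reactants: 6 (2S,5R,6R)-6-[4-(benzyloxy)-3-methoxyphenyl]-2-tert-butyl-1,3,7-trioxaspiro[4.4]nonane-4,8-dione; 7 veratraldehyde
Product: 9 (1R,2R,5R,6S)-2-[4-(benzyloxy)-3-methoxyphenyl]-6-(3,4-dimethoxyphenyl)-1-hydroxy-3,7-dioxabicyclo[3.3.0]octane-4,8-dione, via C5 aldol adduct 8 (not isolated)
Conditions: KN(SiMe3)2 (1.1 equiv), THF, −78 °C, 10 min; 7, −78 to −40 °C; AcOH
Reagents that add atoms: none
Why: Tandem aldol addition–translactonisation, in which the C5 potassium enolate, made and consumed at −78 °C where β-oxygenated lactone enolates are known to outlive E1cB loss of the β-oxygen, bonds to 7 on the ring A face opposite the C1–O bond, the C2 aryl group and the tert-butyl group (sets C5), potassium γ-lactone enolates add to aromatic aldehydes through an open antiperiplanar transition state with erythro preference (sets C6 with the aryl group exo), and the alkoxide of 8 closes ring B by 5-exo-trig attack on the activated acylal carbonyl C8 with expulsion of pivaldehyde, a closure open only to the cis-fused adduct.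

**Step 4**
Reactants: 9 (1R,2R,5R,6S)-2-[4-(benzyloxy)-3-methoxyphenyl]-6-(3,4-dimethoxyphenyl)-1-hydroxy-3,7-dioxabicyclo[3.3.0]octane-4,8-dione
Product: 10 (1R,2R,5R,6S)-2-[4-(benzyloxy)-3-methoxyphenyl]-6-(3,4-dimethoxyphenyl)-3,7-dioxabicyclo[3.3.0]octane-1,4,8-triol (bis-lactol, anomer mixture at C4 and C8)
Conditions: i-Bu2AlH (3.5 equiv), CH2Cl2, −78 °C; aq. potassium sodium tartrate
Reagents that add atoms: none
Why: Partial reduction of γ-lactones with i-Bu2AlH stops at the aluminium hemiacetal at −78 °C (one extra equivalent is used up by the C1 hydroxyl), rings A and B stay closed so that C1, C2, C5 and C6 are untouched, and the two new lactol centres are of no consequence because step 5 removes them.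

**Step 5**
Reactants: 10 bis-lactol
Product: 11 (1S,2R,5R,6S)-2-[4-(benzyloxy)-3-methoxyphenyl]-6-(3,4-dimethoxyphenyl)-3,7-dioxabicyclo[3.3.0]octan-1-ol
Conditions: Et3SiH (6 equiv), BF3·OEt2 (3 equiv), CH2Cl2, −78 to −20 °C; aq. NaHCO3
Reagents that add atoms: none
Why: Ionic hydrogenation of lactols, in which BF3·OEt2 ionises each hemiacetal C–OH bond to a ring oxocarbenium ion that Et3SiH reduces to CH2, and since hemiacetals ionise far more readily than the benzylic ring ethers C2–O3 and C6–O7 (furofurans need hot protic acid to epimerise) the four stereocentres are carried through unchanged, while the tertiary C1 hydroxyl, which cannot give a stabilised cation, is kept.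

**Step 6**
Reactants: 11 (1S,2R,5R,6S)-2-[4-(benzyloxy)-3-methoxyphenyl]-6-(3,4-dimethoxyphenyl)-3,7-dioxabicyclo[3.3.0]octan-1-ol
Product: 12 (1S,2R,5R,6S)-2-[4-(benzyloxy)-3-methoxyphenyl]-6-(3,4-dimethoxyphenyl)-3,7-dioxabicyclo[3.3.0]oct-1-yl acetate
Conditions: Ac2O, Et3N, DMAP (1 equiv), CH2Cl2, 40 °C
Reagents that add atoms: acetic anhydride, CC(=O)OC(C)=O
Why: DMAP-catalysed acylation through the N-acetylpyridinium ion is the standard way to esterify a hindered tertiary alcohol, the C1 hydroxyl is the only one present, and the basic medium excludes benzylic ionisation, so no stereocentre changes.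

**Step 7**
Reactants: 12 (1S,2R,5R,6S)-2-[4-(benzyloxy)-3-methoxyphenyl]-6-(3,4-dimethoxyphenyl)-3,7-dioxabicyclo[3.3.0]oct-1-yl acetate
Product: 13 (1S,2R,5R,6S)-6-(3,4-dimethoxyphenyl)-2-(4-hydroxy-3-methoxyphenyl)-3,7-dioxabicyclo[3.3.0]oct-1-yl acetate (CNP0107105.1)
Conditions: H2 (1 atm), 10% Pd/C, EtOAc, rt, stopped after one equivalent of H2
Reagents that add atoms: none
Why: Catalytic hydrogenolysis cleaves the unhindered primary benzyl aryl ether much faster than the secondary, ring-embedded benzylic ethers C2–O3 and C6–O7 in a neutral aprotic solvent, so stopping after one equivalent of hydrogen should free the phenol and leave the acetate, the furofuran and all four stereocentres intact.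

**Compound list**

1 | L-malic acid | OC(=O)C[C@H](O)C(=O)O | starting material
2 | pivaldehyde | CC(C)(C)C=O | starting material
3 | 2-[(2S,4S)-2-tert-butyl-5-oxo-1,3-dioxolan-4-yl]acetic acid | OC(=O)C[C@@H]1O[C@H](C(C)(C)C)OC1=O | intermediate
4 | 4-(benzyloxy)-3-methoxybenzaldehyde | COc1cc(C=O)ccc1OCc1ccccc1 | starting material
5 | 2-[(2S,4R)-4-{(R)-[4-(benzyloxy)-3-methoxyphenyl](hydroxy)methyl}-2-tert-butyl-5-oxo-1,3-dioxolan-4-yl]acetic acid | OC(=O)C[C@]1([C@H](O)c2ccc(OCc3ccccc3)c(OC)c2)O[C@H](C(C)(C)C)OC1=O | intermediate
6 | (2S,5R,6R)-6-[4-(benzyloxy)-3-methoxyphenyl]-2-tert-butyl-1,3,7-trioxaspiro[4.4]nonane-4,8-dione | COc1cc([C@H]2OC(=O)C[C@@]23O[C@H](C(C)(C)C)OC3=O)ccc1OCc1ccccc1 | intermediate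
7 | veratraldehyde (3,4-dimethoxybenzaldehyde) | COc1ccc(C=O)cc1OC | starting material
8 | (2S,5R,6R,9R)-6-[4-(benzyloxy)-3-methoxyphenyl]-2-tert-butyl-9-[(S)-(3,4-dimethoxyphenyl)(hydroxy)methyl]-1,3,7-trioxaspiro[4.4]nonane-4,8-dione | COc1cc([C@H]2OC(=O)[C@H]([C@H](O)c4ccc(OC)c(OC)c4)[C@@]23O[C@H](C(C)(C)C)OC3=O)ccc1OCc1ccccc1 | intermediate
9 | (1R,2R,5R,6S)-2-[4-(benzyloxy)-3-methoxyphenyl]-6-(3,4-dimethoxyphenyl)-1-hydroxy-3,7-dioxabicyclo[3.3.0]octane-4,8-dione | COc1cc([C@H]2OC(=O)[C@@H]3[C@@H](c4ccc(OC)c(OC)c4)OC(=O)[C@]23O)ccc1OCc1ccccc1 | intermediate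
10 | (1R,2R,5R,6S)-2-[4-(benzyloxy)-3-methoxyphenyl]-6-(3,4-dimethoxyphenyl)-3,7-dioxabicyclo[3.3.0]octane-1,4,8-triol (anomer mixture) | COc1cc([C@H]2OC(O)[C@@H]3[C@@H](c4ccc(OC)c(OC)c4)OC(O)[C@]23O)ccc1OCc1ccccc1 | intermediate
11 | (1S,2R,5R,6S)-2-[4-(benzyloxy)-3-methoxyphenyl]-6-(3,4-dimethoxyphenyl)-3,7-dioxabicyclo[3.3.0]octan-1-ol | COc1cc([C@H]2OC[C@@H]3[C@@H](c4ccc(OC)c(OC)c4)OC[C@]23O)ccc1OCc1ccccc1 | intermediate
12 | (1S,2R,5R,6S)-2-[4-(benzyloxy)-3-methoxyphenyl]-6-(3,4-dimethoxyphenyl)-3,7-dioxabicyclo[3.3.0]oct-1-yl acetate | COc1cc([C@H]2OC[C@@H]3[C@@H](c4ccc(OC)c(OC)c4)OC[C@]23OC(C)=O)ccc1OCc1ccccc1 | intermediate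
13 | (1S,2R,5R,6S)-6-(3,4-dimethoxyphenyl)-2-(4-hydroxy-3-methoxyphenyl)-3,7-dioxabicyclo[3.3.0]oct-1-yl acetate | COc1cc([C@H]2OC[C@@H]3[C@@H](c4ccc(OC)c(OC)c4)OC[C@]23OC(C)=O)ccc1O | target

Total step count: 7
Longest linear sequence: 7 steps (1 to 13)

**Steps most likely to fail**

**Step 2 (key step).**
- What may go wrong: the lithium aldolate of an electron-rich aldehyde may revert by retro-aldol. The competing cyclic transition states may also be poorly discriminated. The result would be low conversion and weak simple diastereoselection at C2.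
- Fallback: a Mukaiyama aldol replaces the lithium aldol. It sets out from 3.
- The same dianion is silylated with Me3SiCl at −78 °C to give the silyl ketene acetal trimethylsilyl 2-[(2S)-2-tert-butyl-5-(trimethylsilyloxy)-1,3-dioxol-4-yl]acetate F1. F1 is combined with 4 and BF3·OEt2 in CH2Cl2 at −78 °C.
- The addition is then irreversible, and the tert-butyl group still decides the face at C1.
- In the open antiperiplanar transition state the aryl group turns away from the CH2CO2SiMe3 branch, which leads to the same C2 configuration.
- Aqueous acid takes off the silyl groups to give 5, and after the PPTS closure the route is rejoined at 6.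

**Step 3.**
- What may go wrong: E1cB opening of the spiro acetal from the C5 enolate (loss of the C1 oxygen and of pivaldehyde) may compete with addition. Erythro selection at C6 may also be incomplete.
- Fallback: the leaving-group ability of the C1 oxygen is removed before enolisation. It sets out from 6.
- K2CO3 in MeOH at 0 °C, followed by brief acidification, exchanges the acetal for the hydroxy ester methyl (2R,3R)-2-[4-(benzyloxy)-3-methoxyphenyl]-3-hydroxy-5-oxooxolane-3-carboxylate F2.
- Two equivalents of KN(SiMe3)2 at −78 °C give the alkoxide–enolate dianion (Fráter–Seebach type). Its β-oxygen is an oxide and cannot leave.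
- The dianion adds to 7 anti to the alkoxide and gives methyl (2R,3R,4R)-2-[4-(benzyloxy)-3-methoxyphenyl]-4-[(S)-(3,4-dimethoxyphenyl)(hydroxy)methyl]-3-hydroxy-5-oxooxolane-3-carboxylate F3.
- The C6 oxygen of F3 lactonises onto the cis methyl ester, in the flask or with cat. PPTS. The route is rejoined at 9.

**Step 5.**
- What may go wrong: the C8 lactol, flanked by the electron-withdrawing C1 hydroxyl, may ionise slowly. The temperature would then have to be raised to the point where the Lewis acid opens benzylic C–O bonds. That would bring epimerisation at C2 or C6, or reductive ring opening.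
- Fallback: both rings are opened on purpose and closed again. It sets out from 9.
- LiAlH4 in THF at 0 °C gives the pentaol (1R,2S,3R,4S)-1-[4-(benzyloxy)-3-methoxyphenyl]-4-(3,4-dimethoxyphenyl)-2,3-bis(hydroxymethyl)butane-1,2,4-triol F4.
- Catalytic camphorsulfonic acid in CH2Cl2 at 0 °C, quenched early with Et3N, ionises only the two p-alkoxybenzylic alcohols.
- The primary hydroxyls at C4 and C8 capture the cations under kinetic control on the face that places each aryl group exo, as in the closure of quinone methides to pinoresinol-type lignans.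
- C2 and C6 are then re-made under the control of C1 and C5. The route is rejoined at 11.

**Further compounds**

F1 | step 2 | trimethylsilyl 2-[(2S)-2-tert-butyl-5-(trimethylsilyloxy)-1,3-dioxol-4-yl]acetate | C[Si](C)(C)OC(=O)CC1=C(O[Si](C)(C)C)O[C@@H](C(C)(C)C)O1
F2 | step 3 | methyl (2R,3R)-2-[4-(benzyloxy)-3-methoxyphenyl]-3-hydroxy-5-oxooxolane-3-carboxylate | COc1cc([C@H]2OC(=O)C[C@]2(O)C(=O)OC)ccc1OCc1ccccc1
F3 | step 3 | methyl (2R,3R,4R)-2-[4-(benzyloxy)-3-methoxyphenyl]-4-[(S)-(3,4-dimethoxyphenyl)(hydroxy)methyl]-3-hydroxy-5-oxooxolane-3-carboxylate | COc1cc([C@H]2OC(=O)[C@H]([C@H](O)c3ccc(OC)c(OC)c3)[C@]2(O)C(=O)OC)ccc1OCc1ccccc1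
F4 | step 5 | (1R,2S,3R,4S)-1-[4-(benzyloxy)-3-methoxyphenyl]-4-(3,4-dimethoxyphenyl)-2,3-bis(hydroxymethyl)butane-1,2,4-triol | COc1cc([C@@H](O)[C@@](O)(CO)[C@H](CO)[C@H](O)c2ccc(OC)c(OC)c2)ccc1OCc1ccccc1
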